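**Strategy.** Both dihydrofuran rings are cut across the two bonds to their aryl-bearing C2 (C2–C3 and O1–C2). In the key step an aryl Grignard reagent adds to an O-Boc salicylaldehyde, Boc migration unmasks an o-quinone methide, and a chiral benzylic sulfonium ylide adds to it. The phenoxide then displaces the sulfide and closes the O1–C2 bond of the hydroxylated dihydrobenzofuran (ring B), giving three bonds and trans C2/C3 under reagent control in one flask. It exploits the ortho relation of O1 and benzylic C3 on the resorcinol-type benzo ring of ring B. The precursor is a brominated, protected 2,4-dihydroxybenzaldehyde; its bromine then carries the same annulation onto the formyl-bearing ring A.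

Key step: step 6

Remarks before the steps:
- Locants: in each dihydrobenzofuran, O1 is the ring oxygen, C2 the carbon bearing the 4-hydroxyphenyl group and C3 the neighbouring benzylic carbon. Ring B is the 6-hydroxy-dihydrobenzofuran that carries the 3,5-dihydroxyphenyl group; ring A is the 5-formyl-dihydrobenzofuran. TBS = tert-butyldimethylsilyl, Boc = tert-butoxycarbonyl.
- Assumption on the sense of induction: the benzylide of (1S,4S,5S)-isothiocineole is taken to react on the face remote from its gem-dimethyl group, which corresponds to (2R) after inversion at the ylide carbon. If a model annulation shows the opposite sense, the (1R,4R,5R) sulfide is used with no other change.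
- Assumption on supply: sulfide 7 and bromide 8 are taken as purchasable.

Step 1
Reactants: 1 5-bromoresorcinol
Product: 3 2-bromo-4,6-dihydroxybenzaldehyde, via iminium chloride 2 (not isolated)
Conditions: POCl3, DMF, MeCN, −15 °C → rt; then H2O, 50 °C
Reagents that add atoms: N,N-dimethylformamide, CN(C)C=O; water, O
Why: Vilsmeier–Haack formylation should occur para to one hydroxyl and ortho to the other (next to bromine) rather than between the two hydroxyls, as in the formylation of orcinol.

Step 2
Reactants: 3 2-bromo-4,6-dihydroxybenzaldehyde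
Product: 4 2-bromo-4-(tert-butyldimethylsilyloxy)-6-hydroxybenzaldehyde
Conditions: TBSCl (1.05 equiv), imidazole, CH2Cl2, 0 °C
Reagents that add atoms: tert-butyldimethylsilyl chloride, CC(C)(C)[Si](C)(C)Cl
Why: Silylation should take the 4-hydroxyl selectively, because it is the more acidic one and is not tied up in the hydrogen bond to the aldehyde.

Step 3
Reactants: 4 2-bromo-4-(tert-butyldimethylsilyloxy)-6-hydroxybenzaldehyde
Product: 5 3-bromo-5-(tert-butyldimethylsilyloxy)-2-formylphenyl tert-butyl carbonate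
Conditions: Boc2O, i-Pr2NEt, DMAP (cat.), THF, 0 °C → rt
Reagents that add atoms: di-tert-butyl dicarbonate, CC(C)(C)OC(=O)OC(=O)OC(C)(C)C
Why: DMAP-catalysed carbonate formation on the remaining chelated phenol is the standard preparation of O-Boc salicylaldehydes and leaves the aryl silyl ether untouched.

Step 4
Reactants: 1 5-bromoresorcinol
Product: 6 1-bromo-3,5-bis(tert-butyldimethylsilyloxy)benzene
Conditions: TBSCl (2.3 equiv), imidazole, DMF, rt
Reagents that add atoms: tert-butyldimethylsilyl chloride, CC(C)(C)[Si](C)(C)Cl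
Why: Exhaustive silylation of both phenols gives an aryl bromide that tolerates magnesium insertion.

Step 5
Reactants: 7 (1S,4S,5S)-isothiocineole; 8 4-(tert-butyldimethylsilyloxy)benzyl bromide
Product: 9 (1S,4S,5S)-6-[4-(tert-butyldimethylsilyloxy)benzyl]-4,7,7-trimethyl-6-thiabicyclo[3.2.1]octan-6-ium tetrafluoroborate
Conditions: NaBF4 (2 equiv), MeCN, rt, dark; trituration with Et2O
Reagents that add atoms: sodium tetrafluoroborate, [Na+].F[B-](F)(F)F
Why: S-alkylation of the sulfide by the activated benzylic bromide, driven by precipitation of NaBr, should occur on the exposed exo lone pair and give one sulfonium diastereomer (sulfur configuration is not written in the SMILES).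

Step 6
Reactants: 5 3-bromo-5-(tert-butyldimethylsilyloxy)-2-formylphenyl tert-butyl carbonate; 6 1-bromo-3,5-bis(tert-butyldimethylsilyloxy)benzene; 9 sulfonium tetrafluoroborate
Product: 13 (2R,3R)-4-bromo-3-[3,5-bis(tert-butyldimethylsilyloxy)phenyl]-6-(tert-butyldimethylsilyloxy)-2-[4-(tert-butyldimethylsilyloxy)phenyl]-2,3-dihydro-1-benzofuran, via Grignard reagent 10 (not isolated), via sulfonium ylide 11 (not isolated), via o-quinone methide 12 (not isolated)
Conditions: 6, Mg, THF, 40 °C (gives 10, 1.05 equiv); 5, THF, −78 °C, 30 min; then 11 (1.5 equiv, from 9 and LiN(SiMe3)2, THF, −78 °C); −78 → 0 °C, 3 h; aq. NH4Cl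
Reagents that add atoms: none
Why: Proposed new method: Grignard reagent 10 adds to the aldehyde of 5, the alkoxide takes over the Boc group from the neighbouring phenol oxygen, and the freed phenoxide expels tert-butyl carbonate to give o-quinone methide 12 (the known O-Boc-salicylaldehyde entry to such methides); ylide 11 adds to the exocyclic carbon of 12 and the phenoxide then displaces the sulfonium group at the benzylic carbon, which forms the O1–C2 bond. The closest known reaction type is the carbonate-mediated [4+1] annulation of sulfonium ylides with o-quinone methides released from 2-(1-tosylalkyl)phenols; its merger with the Boc-transfer release of the methide and with an isothiocineole-derived benzylide as the source of absolute configuration has not been described. The furan ring closes 5-exo-tet by SN2 with inversion at C2. C2 is set by the sulfide, whose ylide is attacked on the face remote from the gem-dimethyl group; C3 is set relative to C2 by the anti addition that places the two aryl groups trans, which is also the thermodynamically preferred arrangement. The step needs the 1,4-addition to outrun oligomerisation of 12 and its capture by excess Grignard reagent, which is secured by using 10 in only slight excess and having 11 present before 12 is released on warming; the aldehyde is consumed before 11 is added, so no epoxide can form.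

Step 7
Reactants: 14 3-formyl-4-hydroxybenzonitrile
Product: 15 tert-butyl 4-cyano-2-formylphenyl carbonate
Conditions: Boc2O, i-Pr2NEt, DMAP (cat.), CH2Cl2, 0 °C → rt
Reagents that add atoms: di-tert-butyl dicarbonate, CC(C)(C)OC(=O)OC(=O)OC(C)(C)C
Why: DMAP-catalysed carbonate formation on the salicylaldehyde hydroxyl gives the second o-quinone methide precursor, with the nitrile as a latent aldehyde.

Step 8
Reactants: 13 ring B bromide; 15 tert-butyl 4-cyano-2-formylphenyl carbonate; 9 sulfonium tetrafluoroborate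
Product: 18 (2R,3R)-3-{(2R,3R)-3-[3,5-bis(tert-butyldimethylsilyloxy)phenyl]-6-(tert-butyldimethylsilyloxy)-2-[4-(tert-butyldimethylsilyloxy)phenyl]-2,3-dihydro-1-benzofuran-4-yl}-2-[4-(tert-butyldimethylsilyloxy)phenyl]-2,3-dihydro-1-benzofuran-5-carbonitrile, via aryllithium 16 (not isolated), via o-quinone methide 17 (not isolated)
Conditions: 13, t-BuLi (2.0 equiv), THF, −78 °C, 10 min; 15 (1.0 equiv), −78 °C; then 9 (1.5 equiv) premixed with LiN(SiMe3)2 (1.5 equiv) in THF at −78 °C in a second flask, and MgBr2·OEt2 (1.2 equiv); −78 → 0 °C; aq. NH4Cl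
Reagents that add atoms: none
Why: Proposed new method: the same annulation as in step 6 (closest known type: carbonate-mediated [4+1] annulation of sulfonium ylides with o-quinone methides), now started by bromine–lithium exchange and 1,2-addition of aryllithium 16 to 15, after which Boc transfer and MgBr2-assisted loss of tert-butyl carbonate release methide 17, and the benzylide of salt 9 (the reagent of step 6, prepared in the same way) adds to it and closes ring A 5-exo-tet; C2 and C3 of ring A should be set (2R,3R, trans) by the same sulfide, whose control is expected to override the more distant centres of ring B, and the nitrile is spared because aryllithium addition to the aldehyde is far faster at −78 °C.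

Step 9
Reactants: 18 bis-dihydrobenzofuran nitrile
Product: 20 (2R,3R)-3-{(2R,3R)-3-[3,5-bis(tert-butyldimethylsilyloxy)phenyl]-6-(tert-butyldimethylsilyloxy)-2-[4-(tert-butyldimethylsilyloxy)phenyl]-2,3-dihydro-1-benzofuran-4-yl}-2-[4-(tert-butyldimethylsilyloxy)phenyl]-2,3-dihydro-1-benzofuran-5-carbaldehyde, via aluminium aldimine 19 (not isolated)
Conditions: i-Bu2AlH (1.3 equiv), CH2Cl2, −78 → −40 °C; then 10% aq. tartaric acid, 0 °C
Reagents that add atoms: water, O
Why: Partial reduction of an aryl nitrile stops at the N-aluminio aldimine, which is hydrolysed to the aldehyde on mild acidic work-up without touching aryl silyl ethers or the benzylic ethers.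

Step 10
Reactants: 20 penta-TBS aldehyde
Product: 21 (2R,3R)-3-[(2R,3R)-3-(3,5-dihydroxyphenyl)-6-hydroxy-2-(4-hydroxyphenyl)-2,3-dihydro-1-benzofuran-4-yl]-2-(4-hydroxyphenyl)-2,3-dihydro-1-benzofuran-5-carbaldehyde (target)
Conditions: Bu4NF (6 equiv), AcOH (6 equiv), THF, 0 °C → rt
Reagents that add atoms: none
Why: Fluoride-mediated cleavage of the five aryl silyl ethers, buffered with acetic acid so that the phenols stay protonated, should avoid phenoxide-driven opening of the O1–C2 bonds and leave all four stereocentres and the aldehyde intact.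

**Compound list**

1 | 5-bromoresorcinol | Oc1cc(O)cc(Br)c1 | starting material
2 | N-[(2-bromo-4,6-dihydroxyphenyl)methylidene]-N-methylmethanaminium chloride | C[N+](C)=Cc1c(O)cc(O)cc1Br.[Cl-] | intermediate
3 | 2-bromo-4,6-dihydroxybenzaldehyde | O=Cc1c(O)cc(O)cc1Br | intermediate
4 | 2-bromo-4-(tert-butyldimethylsilyloxy)-6-hydroxybenzaldehyde | O=Cc1c(O)cc(O[Si](C)(C)C(C)(C)C)cc1Br | intermediate
5 | 3-bromo-5-(tert-butyldimethylsilyloxy)-2-formylphenyl tert-butyl carbonate | O=Cc1c(OC(=O)OC(C)(C)C)cc(O[Si](C)(C)C(C)(C)C)cc1Br | intermediate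
6 | 1-bromo-3,5-bis(tert-butyldimethylsilyloxy)benzene | Brc1cc(O[Si](C)(C)C(C)(C)C)cc(O[Si](C)(C)C(C)(C)C)c1 | intermediate
7 | (1S,4S,5S)-isothiocineole, (1S,4S,5S)-4,7,7-trimethyl-6-thiabicyclo[3.2.1]octane | C[C@H]1CC[C@H]2C[C@@H]1SC2(C)C | starting material
8 | 4-(tert-butyldimethylsilyloxy)benzyl bromide | BrCc1ccc(O[Si](C)(C)C(C)(C)C)cc1 | starting material
9 | (1S,4S,5S)-6-[4-(tert-butyldimethylsilyloxy)benzyl]-4,7,7-trimethyl-6-thiabicyclo[3.2.1]octan-6-ium tetrafluoroborate | C[C@H]1CC[C@H]2C[C@@H]1[S+](Cc1ccc(O[Si](C)(C)C(C)(C)C)cc1)C2(C)C.F[B-](F)(F)F | intermediate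
10 | [3,5-bis(tert-butyldimethylsilyloxy)phenyl]magnesium bromide | Br[Mg]c1cc(O[Si](C)(C)C(C)(C)C)cc(O[Si](C)(C)C(C)(C)C)c1 | intermediate
11 | sulfonium benzylide of 9 (ylide carbon between sulfur and the 4-silyloxyphenyl ring) | C[C@H]1CC[C@H]2C[C@@H]1[S+]([CH-]c1ccc(O[Si](C)(C)C(C)(C)C)cc1)C2(C)C | intermediate
12 | 6-[3,5-bis(tert-butyldimethylsilyloxy)benzylidene]-5-bromo-3-(tert-butyldimethylsilyloxy)cyclohexa-2,4-dien-1-one | O=C1C=C(O[Si](C)(C)C(C)(C)C)C=C(Br)C1=Cc1cc(O[Si](C)(C)C(C)(C)C)cc(O[Si](C)(C)C(C)(C)C)c1 | intermediate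
13 | (2R,3R)-4-bromo-3-[3,5-bis(tert-butyldimethylsilyloxy)phenyl]-6-(tert-butyldimethylsilyloxy)-2-[4-(tert-butyldimethylsilyloxy)phenyl]-2,3-dihydro-1-benzofuran | Brc1cc(O[Si](C)(C)C(C)(C)C)cc2c1[C@@H](c1cc(O[Si](C)(C)C(C)(C)C)cc(O[Si](C)(C)C(C)(C)C)c1)[C@H](c1ccc(O[Si](C)(C)C(C)(C)C)cc1)O2 | intermediate
14 | 3-formyl-4-hydroxybenzonitrile | N#Cc1ccc(O)c(C=O)c1 | starting material
15 | tert-butyl 4-cyano-2-formylphenyl carbonate | N#Cc1ccc(OC(=O)OC(C)(C)C)c(C=O)c1 | intermediate
16 | aryllithium from 13 (lithium in place of bromine at C4) | [Li]c1cc(O[Si](C)(C)C(C)(C)C)cc2c1[C@@H](c1cc(O[Si](C)(C)C(C)(C)C)cc(O[Si](C)(C)C(C)(C)C)c1)[C@H](c1ccc(O[Si](C)(C)C(C)(C)C)cc1)O2 | intermediate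
17 | 3-{[ring B aryl]methylidene}-4-oxocyclohexa-1,5-diene-1-carbonitrile, ring B aryl = the 4-yl group of 13 | O=C1C=CC(C#N)=CC1=Cc1cc(O[Si](C)(C)C(C)(C)C)cc2c1[C@@H](c1cc(O[Si](C)(C)C(C)(C)C)cc(O[Si](C)(C)C(C)(C)C)c1)[C@H](c1ccc(O[Si](C)(C)C(C)(C)C)cc1)O2 | intermediate
18 | (2R,3R,2'R,3'R) penta-TBS bis-dihydrobenzofuran 5-carbonitrile (name as in step 8) | N#Cc1ccc2c(c1)[C@@H](c1cc(O[Si](C)(C)C(C)(C)C)cc3c1[C@@H](c1cc(O[Si](C)(C)C(C)(C)C)cc(O[Si](C)(C)C(C)(C)C)c1)[C@H](c1ccc(O[Si](C)(C)C(C)(C)C)cc1)O3)[C@H](c1ccc(O[Si](C)(C)C(C)(C)C)cc1)O2 | intermediate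
19 | N-(diisobutylaluminio) aldimine of 18 | CC(C)C[Al](CC(C)C)N=Cc1ccc2c(c1)[C@@H](c1cc(O[Si](C)(C)C(C)(C)C)cc3c1[C@@H](c1cc(O[Si](C)(C)C(C)(C)C)cc(O[Si](C)(C)C(C)(C)C)c1)[C@H](c1ccc(O[Si](C)(C)C(C)(C)C)cc1)O3)[C@H](c1ccc(O[Si](C)(C)C(C)(C)C)cc1)O2 | intermediate
20 | (2R,3R,2'R,3'R) penta-TBS bis-dihydrobenzofuran 5-carbaldehyde (name as in step 9) | O=Cc1ccc2c(c1)[C@@H](c1cc(O[Si](C)(C)C(C)(C)C)cc3c1[C@@H](c1cc(O[Si](C)(C)C(C)(C)C)cc(O[Si](C)(C)C(C)(C)C)c1)[C@H](c1ccc(O[Si](C)(C)C(C)(C)C)cc1)O3)[C@H](c1ccc(O[Si](C)(C)C(C)(C)C)cc1)O2 | intermediate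
21 | (2R,3R)-3-[(2R,3R)-3-(3,5-dihydroxyphenyl)-6-hydroxy-2-(4-hydroxyphenyl)-2,3-dihydro-1-benzofuran-4-yl]-2-(4-hydroxyphenyl)-2,3-dihydro-1-benzofuran-5-carbaldehyde | O=Cc1ccc2c(c1)[C@@H](c1cc(O)cc3c1[C@@H](c1cc(O)cc(O)c1)[C@H](c1ccc(O)cc1)O3)[C@H](c1ccc(O)cc1)O2 | target

**Step count and risks**

Total steps: 10. Longest linear sequence: 7 steps (1, 2, 3, 6, 8, 9, 10).

Steps most likely to fail:

1. Step 6 (labelled step). The ylide may decay (1,2-shift or proton transfer) before the methide is released, the methide may oligomerise, or facial control by the sulfide may be incomplete. The fallback uses known chemistry and separates methide release from the low-temperature ylide. It sets out from 4 and 6 and returns at 13. Grignard reagent 10 (2.2 equiv) is added to hydroxy aldehyde 4 to give the stable diaryl carbinol F1. F1 and p-toluenesulfinic acid in CH2Cl2 give sulfone F2, an isolable o-quinone methide precursor. F2, salt 9 and Cs2CO3 in CH2Cl2 at room temperature then give 13 by the established carbonate-mediated [4+1] annulation, in which methide and ylide are both generated slowly under the same mild base.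

2. Step 8 (labelled step). Proton transfer to the hindered aryllithium may outrun its addition, and opposing substrate and reagent preferences may erode diastereoselection. The fallback uses known chemistry, sets out from 13 and 14 and returns at 18. Aryllithium 16 (from 13 and t-BuLi) is added to the sodium phenoxide of 14 (NaH, THF) to give diaryl carbinol F3. p-Toluenesulfinic acid converts F3 into sulfone F4. F4, salt 9 and Cs2CO3 in CH2Cl2 then give 18, with any minor diastereomer removed by chromatography.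

3. Step 1. Formylation may occur between the two hydroxyl groups or twice. The fallback sets out from 1 and returns at 3. Compound 1 is methylated (MeI, K2CO3, acetone) to 1-bromo-3,5-dimethoxybenzene F5. Vilsmeier–Haack formylation of F5, which is directed next to bromine and para to a methoxy group, gives 2-bromo-4,6-dimethoxybenzaldehyde F6. BBr3 in CH2Cl2 then cleaves both methyl ethers to give 3.

**Further compounds**

F1 | step 6 | [3,5-bis(tert-butyldimethylsilyloxy)phenyl][2-bromo-6-hydroxy-4-(tert-butyldimethylsilyloxy)phenyl]methanol | OC(c1c(O)cc(O[Si](C)(C)C(C)(C)C)cc1Br)c1cc(O[Si](C)(C)C(C)(C)C)cc(O[Si](C)(C)C(C)(C)C)c1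
F2 | step 6 | 3-bromo-2-{[3,5-bis(tert-butyldimethylsilyloxy)phenyl](4-methylbenzenesulfonyl)methyl}-5-(tert-butyldimethylsilyloxy)phenol | Cc1ccc(cc1)S(=O)(=O)C(c1c(O)cc(O[Si](C)(C)C(C)(C)C)cc1Br)c1cc(O[Si](C)(C)C(C)(C)C)cc(O[Si](C)(C)C(C)(C)C)c1
F3 | step 8 | 4-hydroxy-3-{hydroxy[ring B aryl]methyl}benzonitrile, ring B aryl = the 4-yl group of 13 | N#Cc1ccc(O)c(c1)C(O)c1cc(O[Si](C)(C)C(C)(C)C)cc2c1[C@@H](c1cc(O[Si](C)(C)C(C)(C)C)cc(O[Si](C)(C)C(C)(C)C)c1)[C@H](c1ccc(O[Si](C)(C)C(C)(C)C)cc1)O2
F4 | step 8 | 4-hydroxy-3-{(4-methylbenzenesulfonyl)[ring B aryl]methyl}benzonitrile | N#Cc1ccc(O)c(c1)C(S(=O)(=O)c1ccc(C)cc1)c1cc(O[Si](C)(C)C(C)(C)C)cc2c1[C@@H](c1cc(O[Si](C)(C)C(C)(C)C)cc(O[Si](C)(C)C(C)(C)C)c1)[C@H](c1ccc(O[Si](C)(C)C(C)(C)C)cc1)O2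
F5 | step 1 | 1-bromo-3,5-dimethoxybenzene | COc1cc(OC)cc(Br)c1
F6 | step 1 | 2-bromo-4,6-dimethoxybenzaldehyde | COc1cc(OC)c(C=O)c(Br)c1
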